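## Structural features

The target 27 is a trans-fused 2,3,3a,4,5,7a-hexahydro-1H-inden-2-one: a cyclopentanone (C1, C2, C3, C3a, C7a) shares the C3a–C7a bond with a cyclohexene (C3a, C4, C5, C6=C7, C7a). Its six stereocentres are contiguous: C1 (Me), C7a, C3a and C3 (Et) on the five-membered ring, then the adjacent quaternary carbons C4 (Et, CO2H) and C5 (Et, E-styryl). H-3a and H-7a are trans, the carboxyl group is cis to H-3a and to the styryl group, and the two ethyl groups on C4 and C5 are cis. C1 and C3 flank the C2 ketone and can epimerise, but each alkyl group is trans to the neighbouring ring-fusion bond, which is the thermodynamically preferred position. Fragile points are these α-centres, the bis-allylic quaternary C5, and the free acid, which strong acid could add back across C6=C7. The real difficulty is the C4–C5 bond between two fully substituted carbons and its configuration relative to the trans ring fusion. The feature the key step exploits is that the acid is a γ,δ-unsaturated acid (O=C–C4–C5–C6=C7) with C4 and C5 as α- and β-carbons and the alkene inside the six-membered ring. This is a Claisen retron folded into the cyclohexene, so a [3,3] shift of a δ-lactone (ring oxygen on C7) makes C4–C5 and the carbocycle at once.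

## Logic of the disconnections

27 ⇒ 26. No skeletal bond is cut; the C2 carbonyl is masked as a dioxolane. A free C2 ketone would be enolised before C4 and would compete in every carbonyl addition at C7. The forward step must hydrolyse a hindered ketal without adding the acid across C6=C7; C1 and C3 are already in their stable configuration.

26 ⇒ 23 (key). The C4–C5 bond is cut and the carboxyl oxygen is reconnected to C7 (retro-[3,3]). In one sentence: an Ireland–Claisen rearrangement of the ring-fixed silyl ketene acetal of the bicyclic δ-lactone 23 turns the lactone into the cyclohexene and joins the two quaternary carbons. The cyclohexene and both quaternary centres disappear and 23 retains only a tertiary carbinol centre (C7) on a trans-disubstituted cyclopentane. The forward step needs the C7 configuration that puts the dienyl arm cis to H-7a, an E C5=C6 alkene, clean enolisation at C4, and a boat-like transition state that tolerates the trans-fused five-membered ring.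

23 ⇒ 21. The C7–ethyl bond and the lactone acyl–oxygen bond are cut. C7 is set by 1,2-induction from C7a, and which of its two carbon substituents enters last decides its configuration, so the ethyl group is added last to the dienyl ketone. The forward step needs Felkin-type facial selectivity, 1,2- rather than conjugate addition, and ketone-over-ester selectivity; the alkoxide then closes the lactone.

21 ⇒ 18 + 5 (through 20). The C6–C7 bond is cut. The E,E-diene is prepared separately and joined as a vinyl-metal to the aldehyde, then the carbinol is oxidised. The forward step needs retention of alkene geometry and aldehyde-over-ester selectivity.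

18 ⇒ 16 ⇒ 15. Functional-group changes only: the formyl group comes from a vinyl group, the ketal from the ketone. A vinyl group is the formyl equivalent that a cuprate can deliver; the ketal must be in place before the alkene is cleaved.

15 ⇒ 13 ⇒ 11. The C3–ethyl bond (enolate alkylation), then the C7a–vinyl and C1–methyl bonds (conjugate addition with enolate trapping) are cut. Each group enters trans to its ring neighbour, so the all-trans array follows from the single stereocentre C3a of 11. The forward steps need kinetic, regioselective enolisation at C3 and fast trapping at C1.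

11 ⇒ 8 + 7 (7 from 6). The C3a–C4 bond is cut. A Mukaiyama–Michael addition anti to the silyloxy group of 8, followed by loss of silanol, relays the chirality of 8 to C3a. C4 is not controlled and need not be.

5 ⇒ 3 + 4, and 3 ⇒ 1. The styryl C=C bond is cut (Horner–Wadsworth–Emmons); the bromo-enal comes from 1 by bromination and dehydrobromination. The forward steps must give E geometry at both alkenes.

## Other disconnections considered

Alternative 1: Cut C4–C5 and C3a–C7a together (retro-[4+2]); this is the disconnection that comes to mind first. The forward key step would be an intramolecular Diels–Alder reaction of the all-E tetraenoic acid A1, whose tether becomes the cyclopentanone. It fails the first test by definition. The diene terminus also carries an inside ethyl group, which disfavours the s-cis conformer. The cycloaddition must set four stereocentres at once (endo/exo and π-face) under control of only the two ketone α-centres, one of which is also allylic and prone to epimerisation in A1. The stereodefined tetraene needs a long linear assembly.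

Alternative 2: Cut C4–C5 alone, ionically. The forward key step would be a 6-endo Michael addition of the C4 ester enolate of 21 to C5 of its own dienone, giving the cyclohexanone A2; C7=O would then be converted to the C6=C7 ethyl alkene and the ester cleaved. In 21 the ketone α- and γ-hydrogens are more acidic than the ester α-hydrogen. A Michael addition joining two fully substituted carbons should be readily reversible, and the open transition state fixes neither enolate geometry nor approach, so the C4/C5 relationship would be uncontrolled. Three further steps would follow where the rearrangement delivers alkene and free acid directly.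

Alternative 3: Cut the exocyclic bonds C5–styryl and C4–ethyl on a preformed hydrindenone. The forward key step would be conjugate addition of a styryl cuprate to the tetrasubstituted enoate A3 and C-ethylation of the resulting enolate, followed by conversion of C7=O to the ethyl-substituted alkene. Cuprate addition to a β,β-dialkyl tetrasubstituted enoate is among the least favourable conjugate additions. The two quaternary centres would be set in two separate intermolecular events with independent facial selectivities, and the alkylation would have to place ethyl syn to the C5 ethyl group with no element enforcing it. The chosen rearrangement sets both centres in one intramolecular event with fixed geometry.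

Key step: step 12

Remark on numbering: locants C1–C7a are those of the hexahydroindene skeleton of 27 and are used for all intermediates.

Assumption: the configuration at C4 (ester or lactone α-carbon) is not controlled before step 12 and is left open in names and SMILES; C4 becomes planar in 24, so both epimers converge.

Assumption: compounds 1, 4, 6 and 8 are taken as commercial.

## Steps

Step 1
Reactants: 1 2-ethylacrolein
Product: 3 (E)-3-bromo-2-ethylprop-2-enal, via dibromide 2 (not isolated)
Conditions: Br2, CH2Cl2, −78 → 0 °C; then Et3N, 0 → 23 °C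
Reagents that add atoms: bromine, BrBr
Why: Bromination–dehydrobromination; there is no α-hydrogen, so HBr can only be lost across C2–C3 with departure of the α-bromine, giving the β-bromo-enal. The E isomer (Br trans to CHO) is the more stable one and should dominate.

Step 2
Reactants: 3 (E)-3-bromo-2-ethylprop-2-enal; 4 diethyl benzylphosphonate
Product: 5 (1E,3E)-1-bromo-2-ethyl-4-phenylbuta-1,3-diene
Conditions: NaH, THF, 0 → 23 °C
Reagents that add atoms: none
Why: Horner–Wadsworth–Emmons olefination; the benzyl phosphonate anion should give the E styryl bond, and the existing bromo-alkene geometry is untouched.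

Step 3
Reactants: 6 methyl butanoate
Product: 7 1-methoxy-1-(trimethylsilyloxy)but-1-ene (E/Z mixture)
Conditions: LDA, THF, −78 °C; TMSCl, −78 → 23 °C; distillation
Reagents that add atoms: chlorotrimethylsilane, C[Si](C)(C)Cl
Why: O-silylation of the lithium ester enolate; the ketene acetal geometry is irrelevant because C4 is not controlled at this stage.

Step 4
Reactants: 8 (R)-4-(tert-butyldimethylsilyloxy)cyclopent-2-en-1-one; 7 1-methoxy-1-(trimethylsilyloxy)but-1-ene
Product: 11 methyl 2-[(1R)-4-oxocyclopent-2-en-1-yl]butanoate, via silyl enol ether 9 (not isolated), via silyloxy ketone 10 (not isolated)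
Conditions: TMSOTf (5 mol %), CH2Cl2, −78 °C; 1 M HCl, THF, 0 °C; then DBU, CH2Cl2, 0 → 23 °C
Reagents that add atoms: none
Why: Mukaiyama–Michael addition anti to the silyloxy group sets C3a; E1cB loss of silanol from 10 then moves the enone so that C7a becomes the new β-carbon. The stereocentre of 8 is thereby relayed to C3a.

Step 5
Reactants: 11 methyl 2-[(1R)-4-oxocyclopent-2-en-1-yl]butanoate
Product: 13 methyl 2-[(1R,2S,3R)-2-ethenyl-3-methyl-4-oxocyclopentyl]butanoate, via magnesium enolate 12 (not isolated)
Conditions: vinylMgBr, CuBr·SMe2 (10 mol %), THF, −78 °C; then MeI, DMPU, −78 → 0 °C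
Reagents that add atoms: vinylmagnesium bromide, C=C[Mg]Br; iodomethane, CI
Why: Copper-catalysed conjugate addition anti to the C3a substituent sets C7a; the regiodefined enolate is methylated at C1 anti to the new vinyl group (conjugate addition–enolate trapping).

Step 6
Reactants: 13 methyl 2-[(1R,2S,3R)-2-ethenyl-3-methyl-4-oxocyclopentyl]butanoate
Product: 15 methyl 2-[(1S,2S,3R,5R)-2-ethenyl-5-ethyl-3-methyl-4-oxocyclopentyl]butanoate, via lithium enolate 14 (not isolated)
Conditions: LDA, THF, −78 °C; EtI, DMPU, −78 → −20 °C
Reagents that add atoms: iodoethane, CCI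
Why: Kinetic deprotonation at the C3 methylene (not the C1 methine or the less acidic ester α-CH) and alkylation anti to the C3a substituent complete the all-trans ring; this is also the thermodynamic arrangement.

Step 7
Reactants: 15 methyl 2-[(1S,2S,3R,5R)-2-ethenyl-5-ethyl-3-methyl-4-oxocyclopentyl]butanoate
Product: 16 methyl 2-[(6R,7S,8S,9R)-8-ethenyl-6-ethyl-9-methyl-1,4-dioxaspiro[4.4]nonan-7-yl]butanoate
Conditions: TMSOCH2CH2OTMS, TMSOTf (cat.), CH2Cl2, −78 → −20 °C
Reagents that add atoms: 1,2-bis(trimethylsilyloxy)ethane, C[Si](C)(C)OCCO[Si](C)(C)C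
Why: Aprotic silyl-triflate-catalysed ketalisation suits a hindered 2,5-dialkylcyclopentanone and leaves the ester and vinyl group alone; no stereocentre is affected.

Step 8
Reactants: 16 methyl 2-[(6R,7S,8S,9R)-8-ethenyl-6-ethyl-9-methyl-1,4-dioxaspiro[4.4]nonan-7-yl]butanoate
Product: 18 methyl 2-[(6R,7S,8S,9R)-6-ethyl-8-formyl-9-methyl-1,4-dioxaspiro[4.4]nonan-7-yl]butanoate, via ozonide 17 (not isolated)
Conditions: O3, CH2Cl2, −78 °C; then PPh3, −78 → 23 °C
Reagents that add atoms: ozone, [O-][O+]=O
Why: Ozonolysis with reductive work-up; the vinyl group is the only alkene, and the trans arrangement at C7a is the stable one for the α-formyl centre.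

Step 9
Reactants: 18 methyl 2-[(6R,7S,8S,9R)-6-ethyl-8-formyl-9-methyl-1,4-dioxaspiro[4.4]nonan-7-yl]butanoate; 5 (1E,3E)-1-bromo-2-ethyl-4-phenylbuta-1,3-diene
Product: 20 methyl 2-[(6R,7S,8S,9R)-6-ethyl-8-[(2E,4E)-3-ethyl-1-hydroxy-5-phenylpenta-2,4-dien-1-yl]-9-methyl-1,4-dioxaspiro[4.4]nonan-7-yl]butanoate (carbinol epimers), via dienyllithium 19 (not isolated)
Conditions: 5, t-BuLi (2 equiv), Et2O, −78 °C; then 18, THF, −78 °C; H2O, −78 °C
Reagents that add atoms: none
Why: Bromine–lithium exchange with retention of alkene geometry and 1,2-addition to the aldehyde, which is far more reactive than the methyl ester at −78 °C. The new carbinol centre is removed in step 10.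

Step 10
Reactants: 20 methyl 2-[(6R,7S,8S,9R)-6-ethyl-8-[(2E,4E)-3-ethyl-1-hydroxy-5-phenylpenta-2,4-dien-1-yl]-9-methyl-1,4-dioxaspiro[4.4]nonan-7-yl]butanoate
Product: 21 methyl 2-[(6R,7R,8S,9R)-6-ethyl-8-[(2E,4E)-3-ethyl-5-phenylpenta-2,4-dienoyl]-9-methyl-1,4-dioxaspiro[4.4]nonan-7-yl]butanoate
Conditions: Dess–Martin periodinane, CH2Cl2, 0 → 23 °C
Reagents that add atoms: none
Why: Neutral oxidation of the dienylic alcohol without touching the diene geometry; both carbinol epimers converge on one ketone.

Step 11
Reactants: 21 methyl 2-[(6R,7R,8S,9R)-6-ethyl-8-[(2E,4E)-3-ethyl-5-phenylpenta-2,4-dienoyl]-9-methyl-1,4-dioxaspiro[4.4]nonan-7-yl]butanoate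
Product: 23 (1R,4aS,5R,7R,7aS)-1,4,5-triethyl-1-[(1E,3E)-2-ethyl-4-phenylbuta-1,3-dien-1-yl]-6,6-(ethylenedioxy)-7-methylhexahydrocyclopenta[c]pyran-3(1H)-one (trans-fused δ-lactone; C7 R in target locants), via cerium alkoxide 22 (not isolated)
Conditions: EtMgBr, CeCl3, THF, −78 °C; then 23 °C; pH 7 buffer
Reagents that add atoms: ethylmagnesium bromide, CC[Mg]Br
Why: The organocerium reagent should add 1,2 to the dienone in preference to conjugate addition or attack on the ester. By the Felkin–Anh model the ethyl group enters anti to the C7a–C3a bond (the flank carrying the branched ester arm) and past H-7a, which gives the C7 R configuration with the dienyl arm cis to H-7a. The tertiary alkoxide then displaces methoxide to close the trans-fused δ-lactone.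

Step 12
Reactants: 23 (1R,4aS,5R,7R,7aS)-1,4,5-triethyl-1-[(1E,3E)-2-ethyl-4-phenylbuta-1,3-dien-1-yl]-6,6-(ethylenedioxy)-7-methylhexahydrocyclopenta[c]pyran-3(1H)-one
Product: 26 (1R,3R,3aS,4S,5R,7aS)-3,4,5,7-tetraethyl-2,2-(ethylenedioxy)-1-methyl-5-[(E)-2-phenylethenyl]-2,3,3a,4,5,7a-hexahydro-1H-indene-4-carboxylic acid, via silyl ketene acetal 24 (not isolated), via silyl ester 25 (not isolated)
Conditions: LDA, TMSCl, Et3N, THF, −78 °C; then toluene, 23 → 80 °C; then aq. citric acid, 23 °C
Reagents that add atoms: none
Why: Deprotonation at C4 with internal TMSCl trapping gives ketene acetal 24, whose C4=C(OSi) geometry is fixed by the lactone ring, so the usual E/Z problem of α,α-disubstituted ester enolates does not arise. 24 is a 2-alkenyl-6-silyloxy-3,4-dihydro-2H-pyran and should undergo a concerted suprafacial [3,3] shift in which C7–O breaks as C4–C5 forms; the closest known reaction type is the Ireland–Claisen rearrangement of silyl ketene acetals of alkenyl lactones to carbocyclic acids. The cyclohexene is closed through the only array the ring allows, a boat-like six-centre transition state bridged by C3a–C7a, not by an ionic exo or endo closure. C4 is set by the C7 stereocentre: the dienyl arm lies cis to H-7a and can reach only one face of C4, which leaves the carboxyl group cis to H-3a, and C7 itself becomes sp2 (a traceless relay). C5 is set by the E geometry of C5=C6: the substituent trans to C7 (styryl) ends cis to the carboxyl group and the cis one (ethyl) ends next to the C4 ethyl group. Because the breaking C7–O bond is long in this donor-substituted, doubly allylic system, C4 and C7 should lie about 3 Å apart in the transition state, so the C3a–C7a bridge stays gauche as the trans-fused cyclopentane demands; the twist sense fits only the C7 epimer used here. The step needs the sigmatropic path to outrun heterolysis of the tertiary dienylic C–O bond, which the silyl (not metal) ketene acetal, the non-polar medium and the low enolisation temperature are chosen to secure. Mild acid then cleaves the silyl ester to 26.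

Step 13
Reactants: 26 (1R,3R,3aS,4S,5R,7aS)-3,4,5,7-tetraethyl-2,2-(ethylenedioxy)-1-methyl-5-[(E)-2-phenylethenyl]-2,3,3a,4,5,7a-hexahydro-1H-indene-4-carboxylic acid
Product: 27 (1R,3R,3aS,4S,5R,7aS)-3,4,5,7-tetraethyl-1-methyl-2-oxo-5-[(E)-2-phenylethenyl]-2,3,3a,4,5,7a-hexahydro-1H-indene-4-carboxylic acid
Conditions: 1 M HCl, THF, 23 → 40 °C
Reagents that add atoms: water, O
Why: Acid hydrolysis of the dioxolane; C1 and C3 already have the stable configuration (each alkyl trans to the adjacent ring-fusion bond), so enolisation cannot erode them. Dilute acid and moderate temperature are chosen so the carboxyl group does not add across C6=C7.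

## Compound list

1 | 2-ethylacrolein | C=C(CC)C=O | starting material
2 | 2,3-dibromo-2-ethylpropanal (racemic, formed in situ) | BrCC(Br)(CC)C=O | intermediate
3 | (E)-3-bromo-2-ethylprop-2-enal | Br/C=C(/C=O)CC | intermediate
4 | diethyl benzylphosphonate | CCOP(=O)(Cc1ccccc1)OCC | starting material
5 | (1E,3E)-1-bromo-2-ethyl-4-phenylbuta-1,3-diene | Br/C=C(CC)/C=C/c1ccccc1 | intermediate
6 | methyl butanoate | CCCC(=O)OC | starting material
7 | 1-methoxy-1-(trimethylsilyloxy)but-1-ene (E/Z mixture) | CCC=C(OC)O[Si](C)(C)C | intermediate
8 | (R)-4-(tert-butyldimethylsilyloxy)cyclopent-2-en-1-one | O=C1C=C[C@H](O[Si](C)(C)C(C)(C)C)C1 | starting material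
9 | methyl 2-[(1S,2R)-2-(tert-butyldimethylsilyloxy)-4-(trimethylsilyloxy)cyclopent-3-en-1-yl]butanoate (formed in situ) | COC(=O)C(CC)[C@H]1[C@H](O[Si](C)(C)C(C)(C)C)CC(O[Si](C)(C)C)=C1 | intermediate
10 | methyl 2-[(1S,2R)-2-(tert-butyldimethylsilyloxy)-4-oxocyclopentyl]butanoate (formed in situ) | COC(=O)C(CC)[C@H]1[C@H](O[Si](C)(C)C(C)(C)C)CC(=O)C1 | intermediate
11 | methyl 2-[(1R)-4-oxocyclopent-2-en-1-yl]butanoate | COC(=O)C(CC)[C@H]1C=CC(=O)C1 | intermediate
12 | bromomagnesium C1=C2 enolate from vinyl addition to 11 (formed in situ) | COC(=O)C(CC)[C@H]1[C@H](C=C)C=C(O[Mg]Br)C1 | intermediate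
13 | methyl 2-[(1R,2S,3R)-2-ethenyl-3-methyl-4-oxocyclopentyl]butanoate | COC(=O)C(CC)[C@H]1[C@H](C=C)[C@@H](C)C(=O)C1 | intermediate
14 | lithium C2=C3 enolate of 13 (formed in situ) | COC(=O)C(CC)[C@H]1[C@H](C=C)[C@@H](C)C(O[Li])=C1 | intermediate
15 | methyl 2-[(1S,2S,3R,5R)-2-ethenyl-5-ethyl-3-methyl-4-oxocyclopentyl]butanoate (all-trans ring) | COC(=O)C(CC)[C@H]1[C@H](C=C)[C@@H](C)C(=O)[C@@H]1CC | intermediate
16 | methyl 2-[(6R,7S,8S,9R)-8-ethenyl-6-ethyl-9-methyl-1,4-dioxaspiro[4.4]nonan-7-yl]butanoate | COC(=O)C(CC)[C@H]1[C@H](C=C)[C@@H](C)C2(OCCO2)[C@@H]1CC | intermediate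
17 | 1,2,4-trioxolane (ozonide) of 16 (formed in situ) | COC(=O)C(CC)[C@H]1[C@H](C3OCOO3)[C@@H](C)C2(OCCO2)[C@@H]1CC | intermediate
18 | methyl 2-[(6R,7S,8S,9R)-6-ethyl-8-formyl-9-methyl-1,4-dioxaspiro[4.4]nonan-7-yl]butanoate | COC(=O)C(CC)[C@H]1[C@H](C=O)[C@@H](C)C2(OCCO2)[C@@H]1CC | intermediate
19 | [(1E,3E)-2-ethyl-4-phenylbuta-1,3-dien-1-yl]lithium (formed in situ) | [Li]/C=C(CC)/C=C/c1ccccc1 | intermediate
20 | methyl 2-[(6R,7S,8S,9R)-6-ethyl-8-[(2E,4E)-3-ethyl-1-hydroxy-5-phenylpenta-2,4-dien-1-yl]-9-methyl-1,4-dioxaspiro[4.4]nonan-7-yl]butanoate (carbinol epimers) | COC(=O)C(CC)[C@H]1[C@H](C(O)/C=C(CC)/C=C/c3ccccc3)[C@@H](C)C2(OCCO2)[C@@H]1CC | intermediate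
21 | methyl 2-[(6R,7R,8S,9R)-6-ethyl-8-[(2E,4E)-3-ethyl-5-phenylpenta-2,4-dienoyl]-9-methyl-1,4-dioxaspiro[4.4]nonan-7-yl]butanoate | COC(=O)C(CC)[C@H]1[C@H](C(=O)/C=C(CC)/C=C/c3ccccc3)[C@@H](C)C2(OCCO2)[C@@H]1CC | intermediate
22 | dichlorocerium alkoxide of the C7 R tertiary alcohol from ethyl addition to 21 (formed in situ) | COC(=O)C(CC)[C@H]1[C@H]([C@@](CC)(O[Ce](Cl)Cl)/C=C(CC)/C=C/c3ccccc3)[C@@H](C)C2(OCCO2)[C@@H]1CC | intermediate
23 | (1R,4aS,5R,7R,7aS)-1,4,5-triethyl-1-[(1E,3E)-2-ethyl-4-phenylbuta-1,3-dien-1-yl]-6,6-(ethylenedioxy)-7-methylhexahydrocyclopenta[c]pyran-3(1H)-one (trans-fused; target locants C7 R, C3a S, C3 R, C1 R, C7a S) | CC[C@@]1(/C=C(CC)/C=C/c2ccccc2)OC(=O)C(CC)[C@H]3[C@H]1[C@@H](C)C4(OCCO4)[C@@H]3CC | intermediate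
24 | trimethylsilyl ketene acetal of 23 (3-trimethylsilyloxy-1,4a,5,6,7,7a-hexahydrocyclopenta[c]pyran; formed in situ) | CC[C@@]1(/C=C(CC)/C=C/c2ccccc2)OC(O[Si](C)(C)C)=C(CC)[C@H]3[C@H]1[C@@H](C)C4(OCCO4)[C@@H]3CC | intermediate
25 | trimethylsilyl ester of 26 (formed in situ) | CCC1=C[C@](/C=C/c2ccccc2)(CC)[C@@](CC)(C(=O)O[Si](C)(C)C)[C@H]3[C@H]1[C@@H](C)C4(OCCO4)[C@@H]3CC | intermediate
26 | (1R,3R,3aS,4S,5R,7aS)-3,4,5,7-tetraethyl-2,2-(ethylenedioxy)-1-methyl-5-[(E)-2-phenylethenyl]-2,3,3a,4,5,7a-hexahydro-1H-indene-4-carboxylic acid | CCC1=C[C@](/C=C/c2ccccc2)(CC)[C@@](CC)(C(=O)O)[C@H]3[C@H]1[C@@H](C)C4(OCCO4)[C@@H]3CC | intermediate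
27 | (1R,3R,3aS,4S,5R,7aS)-3,4,5,7-tetraethyl-1-methyl-2-oxo-5-[(E)-2-phenylethenyl]-2,3,3a,4,5,7a-hexahydro-1H-indene-4-carboxylic acid | CCC1=C[C@](/C=C/c2ccccc2)(CC)[C@@](CC)(C(=O)O)[C@H]2[C@H]1[C@@H](C)C(=O)[C@@H]2CC | target

## Step count and least certain steps

Total: 13 steps. Longest linear sequence: 11 steps (6 → 7 → 11 → … → 27, steps 3–13); from 8 it is 10 steps, and the dienyl branch (steps 1–2) joins at step 9.

**Step 12 (key step).** Most likely to go wrong is heterolysis of the tertiary, doubly allylic C7–O bond of 24 (loss of the silyl carboxylate, then elimination or non-stereospecific recombination) outrunning the concerted shift. The other risk is that the trans-fused cyclopentane raises the barrier of the boat-like transition state so far that the ketene acetal decomposes first.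

Fallback (sets out from 11, returns at 26): the C4–C5 bond is made by an acyclic ester-enolate Claisen rearrangement that forms the styryl double bond, and the ring is closed afterwards by metathesis.
- Copper-catalysed addition of but-1-en-2-ylmagnesium bromide to 11 and methylation as in step 5 would give the C7a-(but-1-en-2-yl) analogue of 13 F1. Ethylation as in step 6 would give the all-trans ketone F2, ketalisation as in step 7 the ketal ester F3, and LiOH the ketal acid F4.
- Methylenation of 3 (Ph3P=CH2) would give (E)-1-bromo-2-ethylbuta-1,3-diene F5. Bromine–lithium exchange, transmetalation to zinc and amino-alcohol-catalysed addition to benzaldehyde would give (1S,2E)-3-ethyl-1-phenylpenta-2,4-dien-1-ol F6.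
- Carbodiimide esterification of F4 with F6 would give the dienyl ester F7. Ireland–Claisen rearrangement (KHMDS, TMSCl, THF, −78 °C, then 23–60 °C) through a chair with phenyl equatorial would give the triene acid F8. This requires the ketene acetal geometry with the ring carbon cis to the allylic oxygen, and separation from the product of the other geometry is the price of this route.
- Ring-closing metathesis between the C5 vinyl and the C7a but-1-en-2-yl groups with a second-generation ruthenium benzylidene catalyst would then give 26.

**Step 11.** Most likely to go wrong is poor facial selectivity in the addition to the C7 ketone, since both flanks of C7a are secondary ring carbons, giving much of the C7 epimer, which cannot reach the required transition state in step 12. Conjugate addition to the dienone and sluggish lactonisation are lesser risks.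

Fallback (sets out from 18, returns at 23): the order in which the two C7 substituents are introduced is reversed, so the same facial bias delivers the opposite C7 configuration. EtMgBr at −78 °C would give the 1-hydroxypropyl compound F9 and Dess–Martin oxidation the ethyl ketone F10. Addition of the dienylcerium reagent from 19 and CeCl3, with lactonisation on warming, would then give 23.

**Step 6.** Most likely to go wrong is proton transfer between enolate 14 and already alkylated ketone during the slow reaction with iodoethane, leading to regio-isomerisation and over-alkylation.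

Fallback (sets out from 13, returns at 15): the ethyl group is built by aldol chemistry. The lithium enolate of 13 and acetaldehyde would give the C3-(1-hydroxyethyl) aldol F11. Mesylation and elimination (MsCl, Et3N; DBU) would give the (E)-ethylidene enone F12. Conjugate reduction with [(Ph3P)CuH]6 and equilibration with DBU would give 15.

**Step 9.** Most likely to go wrong is erosion of the diene geometry, or addition of t-BuLi to the styryl diene during the exchange. The secondary alkoxide of 20 may also lactonise onto the ester, which would block step 10.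

Fallback (sets out from 18, returns at 21): the diene is completed after the C6–C7 bond is made. But-1-ynyllithium would add to 18 to give the propargylic alcohol F13 and Dess–Martin oxidation would give the ynone F14. Rhodium-catalysed syn addition of (E)-2-phenylethenylboronic acid across the alkyne (styryl to C5, hydrogen to C6) would give the E,E-dienone 21.

## Further compounds

F1 | step 12 | methyl 2-[(1R,2S,3R)-2-(but-1-en-2-yl)-3-methyl-4-oxocyclopentyl]butanoate | COC(=O)C(CC)[C@H]1[C@H](C(CC)=C)[C@@H](C)C(=O)C1
F2 | step 12 | methyl 2-[2-(but-1-en-2-yl)-5-ethyl-3-methyl-4-oxocyclopentyl]butanoate (all-trans ring, ring configuration as in 15) | COC(=O)C(CC)[C@H]1[C@H](C(CC)=C)[C@@H](C)C(=O)[C@@H]1CC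
F3 | step 12 | ethylene ketal of F2 (C7a-(but-1-en-2-yl) analogue of 16) | COC(=O)C(CC)[C@H]1[C@H](C(CC)=C)[C@@H](C)C2(OCCO2)[C@@H]1CC
F4 | step 12 | carboxylic acid from F3 | OC(=O)C(CC)[C@H]1[C@H](C(CC)=C)[C@@H](C)C2(OCCO2)[C@@H]1CC
F5 | step 12 | (E)-1-bromo-2-ethylbuta-1,3-diene | Br/C=C(/C=C)CC
F6 | step 12 | (1S,2E)-3-ethyl-1-phenylpenta-2,4-dien-1-ol | C=C/C(CC)=C/[C@@H](c1ccccc1)O
F7 | step 12 | (1S,2E)-3-ethyl-1-phenylpenta-2,4-dien-1-yl ester of F4 | C=C/C(CC)=C/[C@@H](c1ccccc1)OC(=O)C(CC)[C@H]2[C@H](C(CC)=C)[C@@H](C)C3(OCCO3)[C@@H]2CC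
F8 | step 12 | 2-ethyl-2-[ring]-3-ethyl-3-ethenyl-5-phenylpent-4-enoic acid, the ring-opened (C6/C7 seco) precursor of 26 with C4 S and C5 S | C=C[C@](/C=C/c1ccccc1)(CC)[C@@](CC)(C(=O)O)[C@H]2[C@H](C(CC)=C)[C@@H](C)C3(OCCO3)[C@@H]2CC
F9 | step 11 | methyl 2-[(6R,7S,8S,9R)-6-ethyl-8-(1-hydroxypropyl)-9-methyl-1,4-dioxaspiro[4.4]nonan-7-yl]butanoate (carbinol epimers) | COC(=O)C(CC)[C@H]1[C@H](C(O)CC)[C@@H](C)C2(OCCO2)[C@@H]1CC
F10 | step 11 | methyl 2-[6-ethyl-9-methyl-8-propanoyl-1,4-dioxaspiro[4.4]nonan-7-yl]butanoate (ring configuration as in 18) | COC(=O)C(CC)[C@H]1[C@H](C(=O)CC)[C@@H](C)C2(OCCO2)[C@@H]1CC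
F11 | step 6 | methyl 2-[2-ethenyl-5-(1-hydroxyethyl)-3-methyl-4-oxocyclopentyl]butanoate (aldol of 13; C3 and carbinol unassigned) | CC(O)C1C(=O)[C@H](C)[C@@H](C=C)[C@@H]1C(CC)C(=O)OC
F12 | step 6 | methyl 2-[(5E)-2-ethenyl-5-ethylidene-3-methyl-4-oxocyclopentyl]butanoate | C/C=C1/C(=O)[C@H](C)[C@@H](C=C)[C@@H]1C(CC)C(=O)OC
F13 | step 9 | methyl 2-[6-ethyl-8-(1-hydroxypent-2-yn-1-yl)-9-methyl-1,4-dioxaspiro[4.4]nonan-7-yl]butanoate (ring as in 18; carbinol epimers) | COC(=O)C(CC)[C@H]1[C@H](C(O)C#CCC)[C@@H](C)C2(OCCO2)[C@@H]1CC
F14 | step 9 | methyl 2-[6-ethyl-9-methyl-8-(pent-2-ynoyl)-1,4-dioxaspiro[4.4]nonan-7-yl]butanoate (ring as in 18) | COC(=O)C(CC)[C@H]1[C@H](C(=O)C#CCC)[C@@H](C)C2(OCCO2)[C@@H]1CC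
A1 | alternative 1 | (2E,4R,6R,7E,9E,11E)-2,4,8,10-tetraethyl-6-methyl-5-oxo-12-phenyldodeca-2,7,9,11-tetraenoic acid | OC(=O)/C(CC)=C/[C@@H](CC)C(=O)[C@H](C)/C=C(CC)/C=C(CC)/C=C/c1ccccc1
A2 | alternative 2 | methyl ester of the C2 ethylene ketal of the 7-oxo-6,7-dihydro-7-de-ethyl analogue of 27 (Michael adduct; stereocentres as in 26) | O=C1C[C@](/C=C/c2ccccc2)(CC)[C@@](CC)(C(=O)OC)[C@H]3[C@H]1[C@@H](C)C4(OCCO4)[C@@H]3CC
A3 | alternative 3 | methyl 3,5-diethyl-2,2-(ethylenedioxy)-1-methyl-7-oxo-2,3,3a,6,7,7a-hexahydro-1H-indene-4-carboxylate (C1, C3, C3a, C7a as in 27) | COC(=O)C1=C(CC)CC(=O)[C@H]2[C@H]1[C@@H](CC)C3(OCCO3)[C@@H]2C
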